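## Structural features

The target is a 2-aryl-3-methylbenzofuran: a benzene ring (ring A) is fused through the C3a–C7a bond to a furan (ring B), whose C2 carries a 3,4,5-trimethoxyphenyl group (ring C) through a biaryl-type C–C bond and whose C3 carries a methyl group. Ring A is substituted in an unbroken row: hydrogen at C4, methoxy at C5, a free hydroxyl at C6 and an allyl group at C7, the last one wedged between the phenol and the ring oxygen O1. The molecule has no stereocentre, so the only stereochemical elements of the route are transient (C3a, C7 and C7a of the cycloadduct) and all are erased. The fragile points are three: the electron-rich ortho-allylphenol, which oxidants and acids turn into quinone methides, chromenes or dihydrofurans; the terminal allyl double bond, which strong base or metal hydrides move into conjugation; and the electron-rich, fully substituted furan. The real difficulty is not the biaryl bond or the furan but the regiodefined ring A, with two neighbouring oxygens that must be told apart and a carbon substituent at the most hindered position, C7. The key step exploits two facts: C4–C5–C6–C7 is a butadiene unit with oxygen on both inner carbons and allyl on one terminus, and the C3a–C7a bond it must be joined to is the C4=C5 bond of a furan. A nitro group at the future C7a activates that bond as a dienophile and then leaves as nitrous acid.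

## Logic of the disconnections

18 from 17. No skeletal bond is cut; the O–H at C6 is exchanged for an O–Si bond. The reason is that the ortho-allylphenol must never meet the oxidant that aromatises ring A. The gain is a final step that is a neutral fluoride cleavage. The demand is a silyl group that survives steps 7 and 8 and still comes off without touching the allyl group.

17 from 16. Hydrogen is put back on C4 and C7, which takes ring A to the 4,7-dihydro level. This is exactly the oxidation level that a [4+2] addition followed by loss of one molecule of acid delivers. The gain is that C7 becomes an sp3 carbon and C5=C6 an enediol diether, both natural products of a diene addition. The demand is a dehydrogenation that picks the 1,4-cyclohexadiene and spares the allyl group, the furan and the silyl ether.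

16 from 6 and 14, through 15. After the nitro group and H-3a are put back across C3a–C7a, the bonds C3a–C4 and C7–C7a are cut. The cut is made here because these two bonds join a four-carbon unit, which already holds methoxy, silyloxy and allyl in the right order, to a furan double bond. The nitro group on that double bond serves as activator and as leaving group. The gain is large: the whole ring-A problem splits into two fragments of similar size, each three steps from commercial material. The demand is the orientation of the addition (unsubstituted diene terminus to C3a) and the survival of the silyl enol ether under heat and acid.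

14 from 13. The O–Si bond of the dienol ether is cut, which leaves an α-methoxy enone. The ketone has only one enolisable position, so the site of enolisation is not in doubt. The demand is on geometry: the chain must end up trans to the methoxyvinyl group.

13 from 9 and 10, through 11 and 12. The C–C bond between the carbonyl carbon and the methoxy-bearing vinyl carbon is cut. This reveals an acyl-anion equivalent derived from 10 and an acylating agent that stops at the ketone stage. The demand is single addition and a work-up that does not hydrolyse the enol ether.

9 from 7, through 8. The amide C–N bond is cut, back to the commercial acid. The demand is only a mild activation that leaves the terminal alkene alone.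

6 from 4, through 5. The C–N bond at the one free α-position of the furan is cut. Placing the nitration after the biaryl bond keeps the small nitro compound out of the coupling step. The demand is that the furan, and not ring C, takes the electrophile.

4 from 2 and 3. The bond between furan C2 and ring C is cut into a heteroaryl bromide and a commercial arylboron partner. The gain is full convergence of ring C. The demand is an ordinary cross-coupling on a labile bromofuran.

2 from 1. The C–Br bond is cut. The methyl group of 1 directs the halogen to the adjacent α-position, so no blocking group is needed.

## Other disconnections considered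

Alternative 1: The cut is through ring B at C3–C3a and O1–C2, with the allyl group parked for the moment on C3a. In the forward sense an acid ionises 2-allyl-4,4,5-trimethoxycyclohexa-2,5-dienone A2 by loss of methoxide. The propenyl group of (E)-isoelemicin A3 attacks the allyl-bearing ring carbon of the cation, the carbonyl oxygen captures the benzylic cation and the oxocarbenium ion loses its methyl group to give the hydrobenzofuranone A1. A thermal [3,3] shift would then carry the allyl group from C3a to C7, enolisation would give the phenol, and the C2–C3 bond would still have to be dehydrogenated.

- In its favour: both partners are close to commodity phenylpropenes; the two ring-A oxygens arrive differentiated; the sigmatropic shift places the allyl group at C7 intramolecularly; no nitro compound and no organolithium is needed.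
- Against it here: the cation has several electrophilic sites, and the alkene can also add in a [5+2] sense to give bridged bicyclic products, so bond formation at the substituted, allyl-bearing carbon is not assured. Three stereocentres are built only to be destroyed. The final 2,3-dihydrobenzofuran-to-benzofuran oxidation has to be done on the free ortho-allylphenol, the most oxidant-sensitive motif of the molecule, unless protection steps are added.
- Comparison: on step count this alternative is the better one if its cycloaddition is selective (about five or six operations against nine). On structure the two are equals, since both deliver the C5/C6 oxygens already distinguished. On mechanism the chosen plan is safer: its orientation depends on one polar diene–nitroalkene interaction, whereas A1 must win among competing cation–alkene pathways. The chosen end-game also oxidises a 1,4-dihydroarene whose phenol is already silylated, which is easier than dehydrogenating a dihydrofuran ring.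

Alternative 2: The cut is again through ring B, at C3–C3a and O1–C7a. In the forward sense a zerovalent palladium catalyst made from Pd2(dba)3 and Xantphos, with Cs2CO3, arylates the enolate of 1-(3,4,5-trimethoxyphenyl)propan-1-one A6 at the C–I bond of 1-bromo-2-iodo-4-methoxy-5-(methoxymethoxy)benzene A5. The resulting enolate oxygen then couples at the neighbouring C–Br bond and closes the furan to give A4. Removal of the methoxymethyl group, O-allylation and an aromatic Claisen rearrangement would then move the allyl group to C7, the other ortho position being blocked by the methoxy group.

- In its favour: the tandem C- and O-arylation is an established reaction type; the iodide-before-bromide order fixes the orientation of ring A; the ketone is an off-the-shelf compound; the Claisen rearrangement is among the most dependable ways to an ortho-allylphenol and releases the free C6 hydroxyl directly; no energetic or pyrophoric reagent is required.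
- Against it here: A5 has to be prepared in about three steps with regiocontrolled double halogenation. The key step builds none of the C7 substitution, so three further steps, one of them at about 190 °C on an electron-rich benzofuran, follow it.
- Comparison: the step count is about equal (seven to eight against nine, longest linear sequence about seven against six). In predictability this alternative is the better one, because regiochemistry is never left to orbital coefficients. The chosen plan is superior in convergence and in bond economy: one step installs the complete, differentiated ring A including the allyl group. It also avoids the high-temperature rearrangement.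

Alternative 3: The cut is through ring A at C3a–C7a and C6–C7, so that ring A comes from a furan whose oxygen becomes the C6 hydroxyl. In the forward sense heating 4-methoxy-2-[1-(pent-4-en-1-yn-1-yloxy)-1-(3,4,5-trimethoxyphenyl)propan-2-yl]furan A8 would bring the furan diene and the tethered ynol ether together in an intramolecular [4+2] addition. The oxygen bridge of the adduct would open at C3a, helped by the C5 methoxy group, and loss of H-6 would give the phenol A7, with the dihydrofuran ring closed in the same event. Dehydrogenation of C2–C3 would remain.

- In its favour: the tether dictates the regiochemistry completely, and on this point it is better than the chosen plan. The free phenol and the C7 allyl group appear in one step.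
- Against it here: A8 is a long linear construct. It needs a 3-methoxyfuran building block, a coupling that sets two stereocentres later destroyed, and an ynol ether made by elimination and C-allylation of a lithium alkynyl ether. Ynol ethers and 3-alkoxyfurans are acid-labile. An alkynyl ether with a β-hydrogen on its alkyl group can fragment thermally to a ketene and an alkene in competition with the cycloaddition. Diene and dienophile are both electron-rich, so the reaction relies on intramolecularity alone. As in alternative 1, the last oxidation must be done next to the free ortho-allylphenol.
- Comparison: both plans build ring A by a [4+2] addition and both need a final adjustment of oxidation level, so in concept they are equals. The chosen plan is clearly shorter (this alternative would need ten or more steps, most of them linear) and more convergent. The alternative is the more secure in orientation.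

Key step: step 7

Remark on the chemistry: the dienol ether is carried as its tert-butyldimethylsilyl ether (not trimethylsilyl) and solid K2CO3 is added in the cycloaddition, so that the enol ether survives isolation, heat, the nitrous acid released and the quinone oxidant; the (Z) descriptor of 14 means that the chain lies trans to the methoxyvinyl group, i.e. outward in the s-cis diene.

## Route

Step 1
Reactants: 1 3-methylfuran
Product: 2 2-bromo-3-methylfuran
Conditions: NBS (1.0 equiv, in portions), DMF, −10 → 0 °C, dark; pentane extraction, used at once as a solution
Reagents that add atoms: N-bromosuccinimide, O=C1CCC(=O)N1Br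
Why: Electrophilic aromatic bromination with NBS; attack at C2 gives the σ-complex whose charge rests on the methyl-bearing C3 and on oxygen, so C2 should be preferred over C5; the volatile, labile bromide is kept cold and dilute and is not stored.

Step 2
Reactants: 2 2-bromo-3-methylfuran; 3 (3,4,5-trimethoxyphenyl)boronic acid
Product: 4 3-methyl-2-(3,4,5-trimethoxyphenyl)furan
Conditions: Pd(PPh3)4 (3 mol %), K2CO3, THF/H2O, 65 °C
Reagents that add atoms: none
Why: Suzuki–Miyaura cross-coupling; zerovalent palladium inserts into the reactive 2-furyl C–Br bond, the electron-rich arylboronate transmetalates and reductive elimination forms the biaryl bond, with no competing reactive site in either partner.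

Step 3
Reactants: 4 3-methyl-2-(3,4,5-trimethoxyphenyl)furan
Product: 6 3-methyl-5-nitro-2-(3,4,5-trimethoxyphenyl)furan, via acetoxy-nitro-dihydrofuran adduct 5 (not isolated)
Conditions: fuming HNO3 (1.1 equiv), Ac2O, −20 °C; then pyridine, 0 °C → rt
Reagents that add atoms: acetyl nitrate, CC(=O)O[N+](=O)[O-], made in the flask from nitric acid, O[N+](=O)[O-], and acetic anhydride, CC(=O)OC(C)=O (the acetoxy group is carried only in 5)
Why: Nitration of a furan by addition–elimination; acetyl nitrate attacks the only free α-position C5, which is far more nucleophilic than ring C, acetate caps the aryl- and oxygen-stabilised cation at C2 to give 5, and pyridine removes acetic acid to restore the furan; the nitrating agent is generated and consumed cold and dilute and is never isolated.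

Step 4
Reactants: 7 pent-4-enoic acid
Product: 9 N-methoxy-N-methylpent-4-enamide, via 1-(pent-4-enoyl)imidazole 8 (not isolated)
Conditions: CDI, CH2Cl2, rt; then MeNHOMe·HCl, rt
Reagents that add atoms: N,O-dimethylhydroxylamine hydrochloride, CNOC.Cl; 1,1'-carbonyldiimidazole, O=C(n1ccnc1)n1ccnc1 (its imidazole is carried only in 8)
Why: Amide formation through the acyl imidazole; CDI activates the acid with loss of CO2, and the hydroxylamine, freed from its salt by the imidazole released, gives the N-methoxy-N-methylamide without an acid chloride.

Step 5
Reactants: 9 N-methoxy-N-methylpent-4-enamide; 10 methyl vinyl ether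
Product: 13 2-methoxyhepta-1,6-dien-3-one, via 1-methoxyvinyllithium 11 (not isolated), via lithium hemiaminal adduct 12 (not isolated)
Conditions: t-BuLi, THF, −78 → 0 °C; then 9, −78 → −20 °C; aq NH4Cl
Reagents that add atoms: tert-butyllithium, [Li]C(C)(C)C (lithium only in 11 and 12, none of its atoms in 13)
Why: Oxygen-directed α-lithiation of the vinyl ether gives the acyl-anion equivalent 11, which adds only once to the N-methoxy-N-methylamide (Weinreb ketone synthesis) because the chelated adduct 12 persists until the buffered quench; the neutral work-up keeps the acid-labile enol ether of 13 intact.

Step 6
Reactants: 13 2-methoxyhepta-1,6-dien-3-one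
Product: 14 (Z)-3-(tert-butyldimethylsilyloxy)-2-methoxyhepta-1,3,6-triene
Conditions: TBSOTf, Et3N, CH2Cl2, −78 → 0 °C
Reagents that add atoms: tert-butyldimethylsilyl trifluoromethanesulfonate, CC(C)(C)[Si](C)(C)OS(=O)(=O)C(F)(F)F
Why: Soft enolisation; O-silylation of the ketone and deprotonation by Et3N at C4, the only enolisable position, give the cross-conjugated silyl dienol ether, and the (Z) isomer should dominate because it avoids allylic 1,3-strain between the chain and the methoxyvinyl group.

Step 7
Reactants: 6 3-methyl-5-nitro-2-(3,4,5-trimethoxyphenyl)furan; 14 (Z)-3-(tert-butyldimethylsilyloxy)-2-methoxyhepta-1,3,6-triene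
Product: 16 7-allyl-6-(tert-butyldimethylsilyloxy)-5-methoxy-3-methyl-2-(3,4,5-trimethoxyphenyl)-4,7-dihydrobenzofuran (racemic), via nitro cycloadduct 15 (not isolated)
Conditions: 14 (2 equiv), K2CO3 (powdered, 2 equiv), BHT (cat.), 4 Å MS, toluene, 110 °C (reflux), Ar, 48 h; filtration through Et3N-deactivated silica
Reagents that add atoms: none
Why: The nitro group makes the furan C4=C5 bond of 6 an electron-poor nitroalkene that should take up the electron-rich diene 14 in a polar, strongly asynchronous normal-demand Diels–Alder reaction, the closest known reaction type being the cycloaddition of 2-nitrofurans with oxygenated dienes that ends in benzofurans after extrusion of nitrous acid. Bonding should be most advanced between the unsubstituted CH2 terminus of 14, which has the larger HOMO coefficient (raised by the 2-methoxy group and by the alkyl group on the far terminus) and is the less hindered end, and the β-carbon of the nitroalkene (furan C4), so that C3a–C4 leads C7–C7a and methoxy, silyloxy and allyl arrive at C5, C6 and C7. Ring A is closed as a six-membered carbocycle by a [4+2] addition that is suprafacial on both partners, which makes 15 cis-fused with H-3a and the nitro group on the same face. The nitro group of 15 sits on the acetal-type carbon C7a, so ionisation assisted by O1 and loss of H-3a (an E1-type elimination) should be easy at this temperature and restores the aromatic furan, and this irreversible step drains the cycloaddition equilibrium. The only stereocentre left in 16 is C7, formed racemic; its relative configuration in 15 follows from the endo or exo approach and the enol ether geometry of 14, but it is irrelevant because C7 becomes sp2 in step 8. Chemoselectivity rests on the nitro-bearing double bond being the only electron-poor π bond of 6 and on the terminal vinyl group of 14 being unactivated, while the outward position of the chain in the s-cis diene excludes both a 1,5-hydrogen shift and a steric block. K2CO3 takes up the nitrous acid so that neither nitrosation nor acid hydrolysis of the silyl enol ether erodes 16, and open reflux avoids heating a nitro compound in a closed vessel.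

Step 8
Reactants: 16 7-allyl-6-(tert-butyldimethylsilyloxy)-5-methoxy-3-methyl-2-(3,4,5-trimethoxyphenyl)-4,7-dihydrobenzofuran
Product: 17 7-allyl-6-(tert-butyldimethylsilyloxy)-5-methoxy-3-methyl-2-(3,4,5-trimethoxyphenyl)benzofuran
Conditions: DDQ (1.05 equiv), toluene, 0 °C → rt; aq NaHCO3
Reagents that add atoms: none
Why: Dehydrogenation of a 1,4-dihydroarene by DDQ; hydride abstraction from the doubly activated C4 or C7 gives a cation stabilised by the furan and the enol ether oxygens, and proton loss aromatises ring A and erases the C7 stereocentre, while one equivalent at low temperature should spare the allyl group and the still-masked phenol cannot form a quinone methide.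

Step 9
Reactants: 17 7-allyl-6-(tert-butyldimethylsilyloxy)-5-methoxy-3-methyl-2-(3,4,5-trimethoxyphenyl)benzofuran
Product: 18 7-allyl-5-methoxy-3-methyl-2-(3,4,5-trimethoxyphenyl)benzofuran-6-ol
Conditions: TBAF, AcOH (1:1), THF, 0 °C
Reagents that add atoms: none
Why: Fluoride-induced cleavage of the aryl silyl ether, which is fast for phenolic tert-butyldimethylsilyl ethers; the acetic acid buffer keeps the medium near neutral so that the allyl group does not migrate and the electron-rich phenoxide is not left exposed to air.

## Compound list

1 | 3-methylfuran | Cc1ccoc1 | starting material
2 | 2-bromo-3-methylfuran | Cc1ccoc1Br | intermediate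
3 | (3,4,5-trimethoxyphenyl)boronic acid | COc1cc(B(O)O)cc(OC)c1OC | starting material
4 | 3-methyl-2-(3,4,5-trimethoxyphenyl)furan | Cc1ccoc1-c1cc(OC)c(OC)c(OC)c1 | intermediate
5 | 2-acetoxy-3-methyl-5-nitro-2-(3,4,5-trimethoxyphenyl)-2,5-dihydrofuran (racemic mixture of diastereomers, not isolated) | CC(=O)OC1(c2cc(OC)c(OC)c(OC)c2)OC([N+](=O)[O-])C=C1C | intermediate
6 | 3-methyl-5-nitro-2-(3,4,5-trimethoxyphenyl)furan | Cc1cc([N+](=O)[O-])oc1-c1cc(OC)c(OC)c(OC)c1 | intermediate
7 | pent-4-enoic acid | C=CCCC(=O)O | starting material
8 | 1-(1H-imidazol-1-yl)pent-4-en-1-one (not isolated) | C=CCCC(=O)n1ccnc1 | intermediate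
9 | N-methoxy-N-methylpent-4-enamide | C=CCCC(=O)N(C)OC | intermediate
10 | methyl vinyl ether | C=COC | starting material
11 | (1-methoxyvinyl)lithium (not isolated) | [Li]C(=C)OC | intermediate
12 | lithium 2-methoxy-3-[methoxy(methyl)amino]hepta-1,6-dien-3-olate (racemic, not isolated) | C=CCCC(O[Li])(N(C)OC)C(=C)OC | intermediate
13 | 2-methoxyhepta-1,6-dien-3-one | C=CCCC(=O)C(=C)OC | intermediate
14 | (Z)-3-(tert-butyldimethylsilyloxy)-2-methoxyhepta-1,3,6-triene | C=C(OC)/C(O[Si](C)(C)C(C)(C)C)=C/CC=C | intermediate
15 | 7-allyl-6-(tert-butyldimethylsilyloxy)-5-methoxy-3-methyl-7a-nitro-2-(3,4,5-trimethoxyphenyl)-3a,4,7,7a-tetrahydrobenzofuran (racemic, cis-fused with H-3a and nitro on the same face, C7 not controlled, not isolated) | C=CCC1C(O[Si](C)(C)C(C)(C)C)=C(OC)C[C@@H]2C(C)=C(c3cc(OC)c(OC)c(OC)c3)O[C@]12[N+](=O)[O-] | intermediate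
16 | 7-allyl-6-(tert-butyldimethylsilyloxy)-5-methoxy-3-methyl-2-(3,4,5-trimethoxyphenyl)-4,7-dihydrobenzofuran (racemic, one enantiomer drawn) | C=CC[C@H]1C(O[Si](C)(C)C(C)(C)C)=C(OC)Cc2c(C)c(-c3cc(OC)c(OC)c(OC)c3)oc21 | intermediate
17 | 7-allyl-6-(tert-butyldimethylsilyloxy)-5-methoxy-3-methyl-2-(3,4,5-trimethoxyphenyl)benzofuran | C=CCc1c(O[Si](C)(C)C(C)(C)C)c(OC)cc2c(C)c(-c3cc(OC)c(OC)c(OC)c3)oc12 | intermediate
18 | 7-allyl-5-methoxy-3-methyl-2-(3,4,5-trimethoxyphenyl)benzofuran-6-ol | C=CCc1c(O)c(OC)cc2c(C)c(-c3cc(OC)c(OC)c(OC)c3)oc12 | target

## Step count and least certain steps

Total step count: 9. Longest linear sequence: 6 steps (steps 1, 2, 3, 7, 8, 9; the diene branch, steps 4, 5, 6, 7, 8, 9, is equally long).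

Step 7 (key step).
- What may go wrong: the aryl donor at C2 pushes electron density through the furan towards the nitro group, so the cycloaddition may be slow enough for thermal decay or polymerisation of the diene to compete. The silyloxy group could also take control of the orientation and give the reversed adduct, or the nitro group could engage the enol ether in a hetero-Diels–Alder reaction.
- Fallback: it sets out from 6 and 10 and comes back to the route at 18. Lithiated 10 (11, made as in step 5) would be acylated with commercial N,2-dimethoxy-N-methylacetamide to give 1,3-dimethoxybut-3-en-2-one F1. Silylation with TBSOTf and Et3N would give (Z)-2-(tert-butyldimethylsilyloxy)-1,3-dimethoxybuta-1,3-diene F2, a diene polarised by a terminal and an inner methoxy group towards its CH2 end and carrying its own leaving group. Heated with 6 under the conditions of step 7, it should form 6-(tert-butyldimethylsilyloxy)-5,7-dimethoxy-3-methyl-7a-nitro-2-(3,4,5-trimethoxyphenyl)-3a,4,7,7a-tetrahydrobenzofuran F3 (not isolated). F3 should lose nitrous acid and methanol in the same pot and aromatise without an oxidant to 6-(tert-butyldimethylsilyloxy)-5-methoxy-3-methyl-2-(3,4,5-trimethoxyphenyl)benzofuran F4. TBAF would release 5-methoxy-3-methyl-2-(3,4,5-trimethoxyphenyl)benzofuran-6-ol F5, and allyl bromide with K2CO3 in acetone would give 6-(allyloxy)-5-methoxy-3-methyl-2-(3,4,5-trimethoxyphenyl)benzofuran F6. An aromatic Claisen rearrangement (N,N-diethylaniline, 190 °C) can only go to C7, because C5 is blocked, and would give 18.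

Step 3.
- What may go wrong: oxidative opening of the electron-rich 2-arylfuran to an ene-dione, or competing nitration of ring C, because nitrating agents are also oxidants and the substrate carries two electron-rich rings.
- Fallback: it sets out from 2 and comes back at 6. The order of events is inverted so that the nitrating agent meets only a simple furan. 2 would be nitrated under the conditions of step 3 to 2-bromo-3-methyl-5-nitrofuran F7, and the activated C–Br bond of F7 would then be coupled with 3 (Pd(PPh3)4, K2CO3, THF/H2O, 65 °C) to give 6.

Step 6.
- What may go wrong: conjugate addition or oligomerisation of the captodative enone under Lewis-acidic silylation, and loss of the cross-conjugated dienol ether by hydrolysis during isolation. Incomplete geometric control would only lower the amount of reactive diene.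
- Fallback: it sets out from 13 and comes back at 14, forming the two enol ether units in the opposite order. Methanol with catalytic PPTS would add to the enol ether of 13 and give the stable ketal 2,2-dimethoxyhept-6-en-3-one F8. LiHMDS and TBSCl in THF at −78 °C would give (Z)-tert-butyl[(2,2-dimethoxyhepta-3,6-dien-3-yl)oxy]dimethylsilane F9, whose geometry is enforced by the bulky ketal carbon. TMSOTf with excess iPr2NEt in CH2Cl2 at −20 °C would then eliminate methanol from the ketal toward its methyl group and give 14.

Step 8.
- What may go wrong: early loss of the silyl group from the cationic intermediate would expose the phenol, which the quinone would then over-oxidise at the ortho-allylphenol. Slow oxidation at the allylic and benzylic CH2 of the product is also possible if excess oxidant is present.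
- Fallback: it sets out from 16 and comes back at 18, passing 17 by and aromatising by halogenation and elimination with no quinone oxidant. NBS (1.0 equiv, THF, −78 °C) should brominate the enediol diether of 16 at C5 and give 7-allyl-5-bromo-5-methoxy-3-methyl-2-(3,4,5-trimethoxyphenyl)-5,7-dihydrobenzofuran-6(4H)-one F10. Et3N would then remove hydrogen bromide across C4–C5, and the resulting dienone should enolise at once to 18.

## Further compounds

F1 | step 7 | 1,3-dimethoxybut-3-en-2-one | COCC(=O)C(=C)OC
F2 | step 7 | (Z)-2-(tert-butyldimethylsilyloxy)-1,3-dimethoxybuta-1,3-diene | CO/C=C(O[Si](C)(C)C(C)(C)C)/C(=C)OC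
F3 | step 7 | 6-(tert-butyldimethylsilyloxy)-5,7-dimethoxy-3-methyl-7a-nitro-2-(3,4,5-trimethoxyphenyl)-3a,4,7,7a-tetrahydrobenzofuran (racemic, cis-fused, C7 not controlled) | COC1C(O[Si](C)(C)C(C)(C)C)=C(OC)C[C@@H]2C(C)=C(c3cc(OC)c(OC)c(OC)c3)O[C@]12[N+](=O)[O-]
F4 | step 7 | 6-(tert-butyldimethylsilyloxy)-5-methoxy-3-methyl-2-(3,4,5-trimethoxyphenyl)benzofuran | COc1cc2c(C)c(-c3cc(OC)c(OC)c(OC)c3)oc2cc1O[Si](C)(C)C(C)(C)C
F5 | step 7 | 5-methoxy-3-methyl-2-(3,4,5-trimethoxyphenyl)benzofuran-6-ol | COc1cc2c(C)c(-c3cc(OC)c(OC)c(OC)c3)oc2cc1O
F6 | step 7 | 6-(allyloxy)-5-methoxy-3-methyl-2-(3,4,5-trimethoxyphenyl)benzofuran | C=CCOc1cc2oc(-c3cc(OC)c(OC)c(OC)c3)c(C)c2cc1OC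
F7 | step 3 | 2-bromo-3-methyl-5-nitrofuran | Cc1cc([N+](=O)[O-])oc1Br
F8 | step 6 | 2,2-dimethoxyhept-6-en-3-one | C=CCCC(=O)C(C)(OC)OC
F9 | step 6 | (Z)-tert-butyl[(2,2-dimethoxyhepta-3,6-dien-3-yl)oxy]dimethylsilane | CC(OC)(OC)/C(O[Si](C)(C)C(C)(C)C)=C/CC=C
F10 | step 8 | 7-allyl-5-bromo-5-methoxy-3-methyl-2-(3,4,5-trimethoxyphenyl)-5,7-dihydrobenzofuran-6(4H)-one (racemic mixture of diastereomers) | C=CCC1C(=O)C(Br)(OC)Cc2c(C)c(-c3cc(OC)c(OC)c(OC)c3)oc21
A1 | alternative 1 | 3a-allyl-5-methoxy-3-methyl-2-(3,4,5-trimethoxyphenyl)-3,3a-dihydrobenzofuran-6(2H)-one (racemic, aryl trans to methyl) | C=CC[C@]12C=C(OC)C(=O)C=C1O[C@H](c1cc(OC)c(OC)c(OC)c1)[C@H]2C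
A2 | alternative 1 | 2-allyl-4,4,5-trimethoxycyclohexa-2,5-dienone | C=CCC1=CC(OC)(OC)C(OC)=CC1=O
A3 | alternative 1 | (E)-isoelemicin, (E)-1,2,3-trimethoxy-5-(prop-1-en-1-yl)benzene | C/C=C/c1cc(OC)c(OC)c(OC)c1
A4 | alternative 2 | 5-methoxy-6-(methoxymethoxy)-3-methyl-2-(3,4,5-trimethoxyphenyl)benzofuran | COCOc1cc2oc(-c3cc(OC)c(OC)c(OC)c3)c(C)c2cc1OC
A5 | alternative 2 | 1-bromo-2-iodo-4-methoxy-5-(methoxymethoxy)benzene | COCOc1cc(Br)c(I)cc1OC
A6 | alternative 2 | 1-(3,4,5-trimethoxyphenyl)propan-1-one | CCC(=O)c1cc(OC)c(OC)c(OC)c1
A7 | alternative 3 | trans-7-allyl-5-methoxy-3-methyl-2-(3,4,5-trimethoxyphenyl)-2,3-dihydrobenzofuran-6-ol (racemic) | C=CCc1c(O)c(OC)cc2c1O[C@H](c1cc(OC)c(OC)c(OC)c1)[C@H]2C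
A8 | alternative 3 | 4-methoxy-2-[1-(pent-4-en-1-yn-1-yloxy)-1-(3,4,5-trimethoxyphenyl)propan-2-yl]furan (racemic, relative configuration leading to the trans product) | C=CCC#CO[C@H](c1cc(OC)c(OC)c(OC)c1)[C@@H](C)c1cc(OC)co1
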